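Ring C is taken apart at O1–C2 and C3–C4 in one retro-[4+2] step. The plan exploits the ortho placement of O1 and C4 on ring A: the o-quinone methide O1=C8a–C4a=C4, released from a carbonate-protected 2,4-dihydroxybenzyl alcohol, serves as oxadiene, and C2=C3 arrives as an (E)-enol ether that carries the complete ring B on C3 and a trans-2-phenylcyclohexyl auxiliary on the C2 oxygen. The inverse-demand hetero-Diels–Alder reaction closes the pyran ring, unites both halves and sets C3. Ionic removal of the C2 alkoxy group and deprotection complete the synthesis; ring B owes its 1,1-dimethylallyl group to a Claisen rearrangement.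

Key step: step 9

Assumption: the enol ether is taken to react through its s-trans conformer on the face remote from the phenyl group of the auxiliary, which for the (1R,2S)-alcohol and the (E)-alkene leads to the (2S,3R)-adduct; should the sense prove opposite, the equally available (1S,2R)-alcohol is used without other change. The target is (3R).

Step 1
Reactants: 1 2,4-dihydroxybenzaldehyde
Product: 2 2-hydroxy-4-[(3-methylbut-2-en-1-yl)oxy]benzaldehyde
Conditions: prenyl bromide (1.05 equiv), K2CO3, acetone, rt to 40 °C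
Reagents that add atoms: prenyl bromide, CC(C)=CCBr
Why: Williamson etherification: the 2-OH is locked in a hydrogen bond to the formyl group, so the more acidic free 4-OH is alkylated selectively by the allylic bromide.

Step 2
Reactants: 2 2-hydroxy-4-[(3-methylbut-2-en-1-yl)oxy]benzaldehyde
Product: 3 4-[(3-methylbut-2-en-1-yl)oxy]-2-[(triisopropylsilyl)oxy]benzaldehyde
Conditions: TIPSOTf, 2,6-lutidine, CH2Cl2, 0 °C to rt
Reagents that add atoms: triisopropylsilyl trifluoromethanesulfonate, CC(C)[Si](OS(=O)(=O)C(F)(F)F)(C(C)C)C(C)C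
Why: Silylation of the hydrogen-bonded phenol with the reactive silyl triflate gives a bulky, heat-tolerant ether that masks the future 2'-OH and shields C3 of the arene.

Step 3
Reactants: 3 4-[(3-methylbut-2-en-1-yl)oxy]-2-[(triisopropylsilyl)oxy]benzaldehyde
Product: 4 4-hydroxy-5-(2-methylbut-3-en-2-yl)-2-[(triisopropylsilyl)oxy]benzaldehyde
Conditions: EtOH/H2O 4:1, 130 °C, sealed tube
Reagents that add atoms: none
Why: Aromatic Claisen rearrangement ([3,3]-sigmatropic shift with allyl inversion) should deliver the 1,1-dimethylallyl group to C5 because the other ortho position, C3, is buttressed by the triisopropylsilyloxy group, a regiochemical course known for 2-alkoxy-4-prenyloxyaryl carbonyl compounds under water acceleration.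

Step 4
Reactants: 4 4-hydroxy-5-(2-methylbut-3-en-2-yl)-2-[(triisopropylsilyl)oxy]benzaldehyde
Product: 5 5-(2-methylbut-3-en-2-yl)-4-[(3-methylbut-2-en-1-yl)oxy]-2-[(triisopropylsilyl)oxy]benzaldehyde
Conditions: prenyl bromide, K2CO3, acetone, rt
Reagents that add atoms: prenyl bromide, CC(C)=CCBr
Why: Williamson etherification of the only free phenol, acidified by the para formyl group, reinstalls the O-prenyl group next to the new quaternary carbon.

Step 5
Reactants: 5 5-(2-methylbut-3-en-2-yl)-4-[(3-methylbut-2-en-1-yl)oxy]-2-[(triisopropylsilyl)oxy]benzaldehyde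
Product: 6 1-[(E)-2-iodoethenyl]-5-(2-methylbut-3-en-2-yl)-4-[(3-methylbut-2-en-1-yl)oxy]-2-[(triisopropylsilyl)oxy]benzene
Conditions: CrCl2 (6 equiv), CHI3 (2 equiv), THF, 0 °C to rt
Reagents that add atoms: iodoform, IC(I)I
Why: Takai olefination: the geminal dichromium species formed from CHI3 and CrCl2 adds to the aldehyde and eliminates to give the (E)-vinyl iodide selectively without touching the other alkenes.

Step 6
Reactants: 6 1-[(E)-2-iodoethenyl]-5-(2-methylbut-3-en-2-yl)-4-[(3-methylbut-2-en-1-yl)oxy]-2-[(triisopropylsilyl)oxy]benzene; 7 (1R,2S)-2-phenylcyclohexan-1-ol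
Product: 8 1-[(E)-2-{[(1R,2S)-2-phenylcyclohexyl]oxy}ethenyl]-5-(2-methylbut-3-en-2-yl)-4-[(3-methylbut-2-en-1-yl)oxy]-2-[(triisopropylsilyl)oxy]benzene
Conditions: CuI (10 mol %), 3,4,7,8-tetramethyl-1,10-phenanthroline (20 mol %), Cs2CO3, toluene, 80 °C
Reagents that add atoms: none
Why: Ullmann-type CuI-catalysed C–O coupling of a vinyl iodide with a secondary alcohol, which proceeds with retention of the E geometry that later fixes the configuration at C3.

Step 7
Reactants: 1 2,4-dihydroxybenzaldehyde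
Product: 9 2,4-bis[(tert-butoxycarbonyl)oxy]benzaldehyde
Conditions: Boc2O (2.2 equiv), DMAP (cat.), i-Pr2NEt, THF, 0 °C to rt
Reagents that add atoms: di-tert-butyl dicarbonate, CC(C)(C)OC(=O)OC(=O)OC(C)(C)C
Why: DMAP-catalysed O-acylation of both phenols with Boc2O, the ortho carbonate being the later trigger for o-quinone methide release.

Step 8
Reactants: 9 2,4-bis[(tert-butoxycarbonyl)oxy]benzaldehyde
Product: 10 2,4-bis[(tert-butoxycarbonyl)oxy]benzyl alcohol
Conditions: BH3·THF, THF, 0 °C; MeOH quench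
Reagents that add atoms: none
Why: Electrophilic borane reduction of the aldehyde gives the benzylic alcohol through a non-basic boron alkoxide, so the neighbouring aryl carbonate does not migrate before it is wanted.

Step 9
Reactants: 8 1-[(E)-2-{[(1R,2S)-2-phenylcyclohexyl]oxy}ethenyl]-5-(2-methylbut-3-en-2-yl)-4-[(3-methylbut-2-en-1-yl)oxy]-2-[(triisopropylsilyl)oxy]benzene; 10 2,4-bis[(tert-butoxycarbonyl)oxy]benzyl alcohol
Product: 13 (2S,3R)-configured 2-{[(1R,2S)-2-phenylcyclohexyl]oxy}isoflavan acetal bearing 7-O-Boc and the silyl-protected ring B, via chloromagnesium phenoxide carbonate 11 (not isolated), via o-quinone methide 12 (not isolated)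
Conditions: 10 (2.5 equiv), t-BuMgCl (2.5 equiv, added last), toluene/Et2O, −78 °C, slow warming to rt
Reagents that add atoms: none
Why: t-BuMgCl deprotonates 10, the magnesium alkoxide takes over the ortho Boc group (11), and 1,4-elimination of tert-butyl carbonate releases o-quinone methide 12, whose electron-poor oxadiene O1=C8a–C4a=C4 adds the electron-rich C2=C3 of 8 in an inverse-electron-demand hetero-Diels–Alder reaction. The closest known reaction type is the three-component generation of o-quinone methides from ortho-carbonate benzyl alcohols and their [4+2] capture by enol ethers, chiral 2-phenylcyclohexyl enol ethers included. Ring C is closed by an intermolecular [4+2] cycloaddition that forms O1–C2 and C3–C4 together through an asynchronous transition state in which C3–C4 bonding leads. C3 is controlled by the auxiliary, whose phenyl group shields one face of the enol ether, together with the E geometry; C2 (alkoxy trans to the aryl group) follows from suprafacial addition and is erased in step 10, so both C2 epimers converge. Regiochemistry is secured by polarity, the nucleophilic β-carbon (C3) bonding to the methide carbon C4 and O1 to the oxocarbenium carbon C2. The cycloaddition must outrun self-condensation of 12, which the slow, temperature-controlled release of 12 in the presence of the electron-rich β-aryl enol ether and the electron-withdrawing carbonate on the future O7 are meant to secure.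

Step 10
Reactants: 13 (2S,3R)-configured 2-{[(1R,2S)-2-phenylcyclohexyl]oxy}isoflavan acetal
Product: 14 tert-butyl (3R)-3-{5-(2-methylbut-3-en-2-yl)-4-[(3-methylbut-2-en-1-yl)oxy]-2-[(triisopropylsilyl)oxy]phenyl}-3,4-dihydro-2H-chromen-7-yl carbonate
Conditions: Et3SiH (5 equiv), TMSOTf (0.2 equiv), CH2Cl2, −78 °C
Reagents that add atoms: none
Why: Ionic hydrogenation of the mixed acetal: the silyl triflate ionises the more basic exocyclic alkoxy group to the cyclic oxocarbenium ion, which Et3SiH should reduce at −78 °C faster than the C3 proton can be lost, so the C3 configuration is carried through.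

Step 11
Reactants: 14 tert-butyl (3R)-3-{5-(2-methylbut-3-en-2-yl)-4-[(3-methylbut-2-en-1-yl)oxy]-2-[(triisopropylsilyl)oxy]phenyl}-3,4-dihydro-2H-chromen-7-yl carbonate
Product: 15 Manuifolin D
Conditions: Bu4NF, THF, 0 °C; then K2CO3 (cat.), MeOH, rt
Reagents that add atoms: none
Why: Fluoride cleavage of the aryl silyl ether and base-catalysed methanolysis of the aryl carbonate are both non-acidic, so the prenyl ether and the two alkenes should remain intact.

Compound list
1 | 2,4-dihydroxybenzaldehyde | O=Cc1ccc(O)cc1O | starting material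
2 | 2-hydroxy-4-[(3-methylbut-2-en-1-yl)oxy]benzaldehyde | CC(C)=CCOc1ccc(C=O)c(O)c1 | intermediate
3 | 4-[(3-methylbut-2-en-1-yl)oxy]-2-[(triisopropylsilyl)oxy]benzaldehyde | CC(C)=CCOc1ccc(C=O)c(O[Si](C(C)C)(C(C)C)C(C)C)c1 | intermediate
4 | 4-hydroxy-5-(2-methylbut-3-en-2-yl)-2-[(triisopropylsilyl)oxy]benzaldehyde | C=CC(C)(C)c1cc(C=O)c(O[Si](C(C)C)(C(C)C)C(C)C)cc1O | intermediate
5 | 5-(2-methylbut-3-en-2-yl)-4-[(3-methylbut-2-en-1-yl)oxy]-2-[(triisopropylsilyl)oxy]benzaldehyde | C=CC(C)(C)c1cc(C=O)c(O[Si](C(C)C)(C(C)C)C(C)C)cc1OCC=C(C)C | intermediate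
6 | 1-[(E)-2-iodoethenyl]-5-(2-methylbut-3-en-2-yl)-4-[(3-methylbut-2-en-1-yl)oxy]-2-[(triisopropylsilyl)oxy]benzene | C=CC(C)(C)c1cc(/C=C/I)c(O[Si](C(C)C)(C(C)C)C(C)C)cc1OCC=C(C)C | intermediate
7 | (1R,2S)-2-phenylcyclohexan-1-ol (trans) | O[C@@H]1CCCC[C@H]1c1ccccc1 | starting material
8 | 1-[(E)-2-{[(1R,2S)-2-phenylcyclohexyl]oxy}ethenyl]-5-(2-methylbut-3-en-2-yl)-4-[(3-methylbut-2-en-1-yl)oxy]-2-[(triisopropylsilyl)oxy]benzene | C=CC(C)(C)c1cc(/C=C/O[C@@H]2CCCC[C@H]2c2ccccc2)c(O[Si](C(C)C)(C(C)C)C(C)C)cc1OCC=C(C)C | intermediate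
9 | 2,4-bis[(tert-butoxycarbonyl)oxy]benzaldehyde | CC(C)(C)OC(=O)Oc1ccc(C=O)c(OC(=O)OC(C)(C)C)c1 | intermediate
10 | 2,4-bis[(tert-butoxycarbonyl)oxy]benzyl alcohol | CC(C)(C)OC(=O)Oc1ccc(CO)c(OC(=O)OC(C)(C)C)c1 | intermediate
11 | chloromagnesium 5-[(tert-butoxycarbonyl)oxy]-2-{[(tert-butoxycarbonyl)oxy]methyl}phenoxide (after carbonate transfer to the benzylic oxygen) | CC(C)(C)OC(=O)OCc1ccc(OC(=O)OC(C)(C)C)cc1O[Mg]Cl | intermediate
12 | tert-butyl (4-methylidene-3-oxocyclohexa-1,5-dien-1-yl) carbonate (o-quinone methide) | C=C1C=CC(OC(=O)OC(C)(C)C)=CC1=O | intermediate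
13 | tert-butyl (2S,3R)-3-{5-(2-methylbut-3-en-2-yl)-4-[(3-methylbut-2-en-1-yl)oxy]-2-[(triisopropylsilyl)oxy]phenyl}-2-{[(1R,2S)-2-phenylcyclohexyl]oxy}-3,4-dihydro-2H-chromen-7-yl carbonate | CC(C)(C)OC(=O)Oc1ccc2c(c1)O[C@H](O[C@@H]1CCCC[C@H]1c1ccccc1)[C@@H](c1cc(C(C)(C)C=C)c(OCC=C(C)C)cc1O[Si](C(C)C)(C(C)C)C(C)C)C2 | intermediate
14 | tert-butyl (3R)-3-{5-(2-methylbut-3-en-2-yl)-4-[(3-methylbut-2-en-1-yl)oxy]-2-[(triisopropylsilyl)oxy]phenyl}-3,4-dihydro-2H-chromen-7-yl carbonate | CC(C)(C)OC(=O)Oc1ccc2c(c1)OC[C@@H](c1cc(C(C)(C)C=C)c(OCC=C(C)C)cc1O[Si](C(C)C)(C(C)C)C(C)C)C2 | intermediate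
15 | Manuifolin D, (3R)-3-{2-hydroxy-5-(2-methylbut-3-en-2-yl)-4-[(3-methylbut-2-en-1-yl)oxy]phenyl}-3,4-dihydro-2H-chromen-7-ol | C=CC(C)(C)c1cc([C@@H]2COc3cc(O)ccc3C2)c(O)cc1OCC=C(C)C | target

Total step count: 11. Longest linear sequence: 9 steps (steps 1 to 6, 9, 10 and 11, from 2,4-dihydroxybenzaldehyde).

Steps most likely to fail

Step 9. Self-condensation of the o-quinone methide may outrun its capture by the hindered β-aryl enol ether, or the auxiliary may discriminate the two faces of the enol ether poorly. The fallback builds C3–C4 by enolate alkylation and closes O1–C2 by an intramolecular Mitsunobu reaction; it sets out from 8 (and uses 10) and comes back at 15. Mild acidic hydrolysis of 8 (oxalic acid, wet THF) gives the arylacetaldehyde F1 and returns 7. Pinnick oxidation (NaClO2, NaH2PO4, 2-methylbut-2-ene, t-BuOH/H2O) gives the arylacetic acid F2. Activation with pivaloyl chloride/Et3N and acylation of (R)-4-benzyl-1,3-oxazolidin-2-one, lithiated with n-BuLi, gives the imide F3. Evans alkylation of its sodium enolate (NaN(SiMe3)2, THF, −78 °C) with the benzyl bromide F4, made from 10 by an Appel reaction (CBr4, PPh3), should give the (2R)-alkylated imide F5, the electrophile entering opposite the benzyl group of the auxiliary. Reductive removal of the auxiliary with LiBH4 followed by K2CO3/MeOH cleavage of both carbonates gives the triol F6. Mitsunobu etherification (PPh3, diisopropyl azodicarboxylate, THF, high dilution) joins the ring A ortho phenol to the primary alcohol, the 2'-oxygen being blocked by silicon, and gives the silyl-protected isoflavan F7. Bu4NF then converts F7 into 15.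

Step 10. The oxocarbenium ion may lose its C3 proton reversibly (4H-chromene formation), eroding the C3 configuration, or the Lewis acid may cleave or shift the prenyl ether. The fallback sets out from 13 and comes back at 15. Brief aqueous acid hydrolysis (1 M HCl, THF, 0 °C) of the acetal gives the lactol F8 and returns 7. The lactol is in equilibrium with the open α-aryl aldehyde, so hydrogenation under dynamic kinetic resolution turns epimerisation at C3 into an asset. The catalyst is a RuCl2(spiro-diphosphine)(1,2-diamine) complex such as RuCl2[(S)-DMM-SDP][(R,R)-DACH] or its mirror image, whichever delivers the (R)-alcohol, with KOt-Bu, i-PrOH and H2. With loss of the carbonate under the basic conditions this gives the triol F6 of the first fallback. Mitsunobu closure to F7 and desilylation to 15 follow as described there.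

Step 3. At the rearrangement temperature the prenyl group may be lost, the ortho-(1,1-dimethylallyl)phenol may cyclise onto its alkene, or solvolysis of the silyl ether may redirect the migration to C3. The fallback installs the 1,1-dimethylallyl group by cross-coupling; it sets out from 1 and comes back at 5. Bromination of 1 (Br2, AcOH) at C5 gives 5-bromo-2,4-dihydroxybenzaldehyde F9. A γ-selective Suzuki–Miyaura coupling with prenylboronic acid pinacol ester (Pd(OAc)2, 1,1'-bis(di-tert-butylphosphino)ferrocene, K3PO4, THF/H2O) gives 2,4-dihydroxy-5-(2-methylbut-3-en-2-yl)benzaldehyde F10. O-Prenylation of the unchelated 4-OH (prenyl bromide, K2CO3, acetone) gives the 2-hydroxy aldehyde F11, and silylation as in step 2 gives 5.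

Further compounds
F1 | step 9 | {5-(2-methylbut-3-en-2-yl)-4-[(3-methylbut-2-en-1-yl)oxy]-2-[(triisopropylsilyl)oxy]phenyl}acetaldehyde | C=CC(C)(C)c1cc(CC=O)c(O[Si](C(C)C)(C(C)C)C(C)C)cc1OCC=C(C)C
F2 | step 9 | {5-(2-methylbut-3-en-2-yl)-4-[(3-methylbut-2-en-1-yl)oxy]-2-[(triisopropylsilyl)oxy]phenyl}acetic acid | C=CC(C)(C)c1cc(CC(=O)O)c(O[Si](C(C)C)(C(C)C)C(C)C)cc1OCC=C(C)C
F3 | step 9 | (4R)-4-benzyl-3-({5-(2-methylbut-3-en-2-yl)-4-[(3-methylbut-2-en-1-yl)oxy]-2-[(triisopropylsilyl)oxy]phenyl}acetyl)-1,3-oxazolidin-2-one | C=CC(C)(C)c1cc(CC(=O)N2C(=O)OC[C@H]2Cc2ccccc2)c(O[Si](C(C)C)(C(C)C)C(C)C)cc1OCC=C(C)C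
F4 | step 9 | 2,4-bis[(tert-butoxycarbonyl)oxy]benzyl bromide | CC(C)(C)OC(=O)Oc1ccc(CBr)c(OC(=O)OC(C)(C)C)c1
F5 | step 9 | (4R)-4-benzyl-3-[(2R)-3-{2,4-bis[(tert-butoxycarbonyl)oxy]phenyl}-2-{5-(2-methylbut-3-en-2-yl)-4-[(3-methylbut-2-en-1-yl)oxy]-2-[(triisopropylsilyl)oxy]phenyl}propanoyl]-1,3-oxazolidin-2-one | CC(C)(C)OC(=O)Oc1ccc(C[C@@H](C(=O)N2C(=O)OC[C@H]2Cc2ccccc2)c2cc(C(C)(C)C=C)c(OCC=C(C)C)cc2O[Si](C(C)C)(C(C)C)C(C)C)c(OC(=O)OC(C)(C)C)c1
F6 | step 9 | 4-[(2R)-3-hydroxy-2-{5-(2-methylbut-3-en-2-yl)-4-[(3-methylbut-2-en-1-yl)oxy]-2-[(triisopropylsilyl)oxy]phenyl}propyl]benzene-1,3-diol | OC[C@H](Cc1ccc(O)cc1O)c1cc(C(C)(C)C=C)c(OCC=C(C)C)cc1O[Si](C(C)C)(C(C)C)C(C)C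
F7 | step 9 | (3R)-3-{5-(2-methylbut-3-en-2-yl)-4-[(3-methylbut-2-en-1-yl)oxy]-2-[(triisopropylsilyl)oxy]phenyl}-3,4-dihydro-2H-chromen-7-ol | Oc1ccc2c(c1)OC[C@@H](c1cc(C(C)(C)C=C)c(OCC=C(C)C)cc1O[Si](C(C)C)(C(C)C)C(C)C)C2
F8 | step 10 | tert-butyl (3R)-2-hydroxy-3-{5-(2-methylbut-3-en-2-yl)-4-[(3-methylbut-2-en-1-yl)oxy]-2-[(triisopropylsilyl)oxy]phenyl}-3,4-dihydro-2H-chromen-7-yl carbonate (lactol, anomeric mixture) | CC(C)(C)OC(=O)Oc1ccc2c(c1)OC(O)[C@@H](c1cc(C(C)(C)C=C)c(OCC=C(C)C)cc1O[Si](C(C)C)(C(C)C)C(C)C)C2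
F9 | step 3 | 5-bromo-2,4-dihydroxybenzaldehyde | O=Cc1cc(Br)c(O)cc1O
F10 | step 3 | 2,4-dihydroxy-5-(2-methylbut-3-en-2-yl)benzaldehyde | C=CC(C)(C)c1cc(C=O)c(O)cc1O
F11 | step 3 | 2-hydroxy-5-(2-methylbut-3-en-2-yl)-4-[(3-methylbut-2-en-1-yl)oxy]benzaldehyde | C=CC(C)(C)c1cc(C=O)c(O)cc1OCC=C(C)C
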